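**Retrosynthetic overview**
- The last operations are tert-butyl ester cleavage, O-methylation and closure of both pyranone rings at O1–C2 by lactonisation of 3,5-diketo esters.
- Key disconnection: the C5–C6 bond of both pyranones. Each pyranone C6 sits on a quaternary, methyl-bearing cyclobutane carbon (C3 and C4), so both bonds are made by γ-aldol addition of an acetoacetate dianion to a non-enolisable neopentyl cis-dialdehyde.
- The dialdehyde comes from ozonolysis of the cyclobutene ring of a 1,4-dimethylbicyclo[2.2.0]hex-5-ene-2,3-diester, itself made by bis-decarboxylation of a maleic anhydride photoadduct.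
- That adduct comes from a [2+2] photoaddition of maleic anhydride anti to the two esters of a 3,4-dimethylcyclobutene-1,2-diester (this puts the esters cis to the methyls and trans to the future pyranones); the cyclobutene comes from maleic anhydride and but-2-yne.
- Ring order: cyclobutane (step 1), an auxiliary second four-membered ring (step 4, removed in steps 5–6), then both pyranones together (step 9).

Key step: step 7

Remark: the target has a mirror plane through the midpoints of the C1–C2 and C3–C4 bonds (1R,2S,3R,4S, meso). It is therefore achiral, and only relative configuration has to be controlled.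

**Route**

Step 1
Reactants: 1 maleic anhydride; 2 but-2-yne
Product: 3 cis-3,4-dimethylcyclobut-3-ene-1,2-dicarboxylic anhydride (meso)
Conditions: 2 (5 equiv), Ph2CO (0.1 equiv), EtOAc, hν (medium-pressure Hg, Pyrex), 0–5 °C
Reagents that add atoms: none
Why: Triplet-sensitised [2+2] photocycloaddition of maleic anhydride to an alkyne should give the cyclobutene; the two new CH centres are held cis by the five-membered anhydride, and excess but-2-yne keeps the product from taking up a second maleic anhydride.

Step 2
Reactants: 3 cis-3,4-dimethylcyclobut-3-ene-1,2-dicarboxylic anhydride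
Product: 4 cis-2-(tert-butoxycarbonyl)-3,4-dimethylcyclobut-3-ene-1-carboxylic acid (racemic)
Conditions: t-BuOH (5 equiv), DMAP (0.2 equiv), CH2Cl2, 40 °C; aq. citric acid wash
Reagents that add atoms: tert-butanol, CC(C)(C)O
Why: DMAP-catalysed alcoholysis of the strained meso anhydride should give the cis half-ester without a base strong enough to epimerise the allylic α-CH centres, and both enantiomers of 4 converge on meso 5.

Step 3
Reactants: 4 cis-2-(tert-butoxycarbonyl)-3,4-dimethylcyclobut-3-ene-1-carboxylic acid
Product: 5 di-tert-butyl cis-3,4-dimethylcyclobut-3-ene-1,2-dicarboxylate (meso)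
Conditions: Cl3CC(=NH)Ot-Bu (2 equiv), CH2Cl2/cyclohexane, rt
Reagents that add atoms: tert-butyl 2,2,2-trichloroacetimidate, CC(C)(C)OC(=N)C(Cl)(Cl)Cl
Why: The acid protonates the imidate and is then tert-butylated (trichloroacetimidate esterification) under near-neutral conditions at room temperature, so neither the cis α-centres nor the heat- and acid-sensitive cyclobutene should suffer.

Step 4
Reactants: 5 di-tert-butyl cis-3,4-dimethylcyclobut-3-ene-1,2-dicarboxylate; 1 maleic anhydride
Product: 6 2,3-bis(tert-butoxycarbonyl)-1,4-dimethylbicyclo[2.2.0]hexane-5,6-dicarboxylic anhydride (meso; both esters cis to the bridgehead methyls and trans to the new ring; anhydride cis-fused and drawn exo)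
Conditions: 1 (1.5 equiv), acetophenone (sens.), MeCN, hν (Pyrex), 0–10 °C
Reagents that add atoms: none
Why: Sensitised [2+2] photocycloaddition of triplet maleic anhydride to the tetrasubstituted ring alkene (the reaction that gives 2:1 adducts from alkynes) should occur on the face anti to both tert-butyl esters, which sets the two quaternary centres with the methyls cis and the new ring carbons trans to the esters; the two new CH centres are cis by the anhydride ring, and their orientation does not matter because they are removed in step 5.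

Step 5
Reactants: 6 2,3-bis(tert-butoxycarbonyl)-1,4-dimethylbicyclo[2.2.0]hexane-5,6-dicarboxylic anhydride
Product: 8 di-tert-butyl 1,4-dimethylbicyclo[2.2.0]hex-5-ene-2,3-dicarboxylate (meso; both esters exo = cis to the bridgehead methyls), via cis-diacid 7 (not isolated)
Conditions: H2O (1.1 equiv), pyridine, rt; then Pb(OAc)4 (1.3 equiv), O2, 55 °C
Reagents that add atoms: none
Why: After opening of the anhydride, lead tetraacetate oxidative bis-decarboxylation of the vicinal cis-diacid should give the cyclobutene, as in the classical routes to bicyclo[2.2.0]hexenes; the tert-butyl esters carry no free acid and the temperature stays far below that of thermal opening of the bicyclo[2.2.0]hexene.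

Step 6
Reactants: 8 di-tert-butyl 1,4-dimethylbicyclo[2.2.0]hex-5-ene-2,3-dicarboxylate
Product: 10 di-tert-butyl (1R,2S,3R,4S)-3,4-diformyl-3,4-dimethylcyclobutane-1,2-dicarboxylate (meso; Me/Me/CO2t-Bu/CO2t-Bu on one face and both CHO on the other), via secondary ozonide 9 (not isolated)
Conditions: O3, CH2Cl2, −78 °C; then PPh3 (1.2 equiv), −78 °C → rt; kept dry and used at once
Reagents that add atoms: ozone, [O-][O+]=O
Why: Ozonolysis with phosphine reduction of the ozonide cleaves the only C=C bond and leaves a formyl group on each quaternary carbon, cis to one another because they came from one ring; no centre can epimerise since both aldehydes are non-enolisable.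

Step 7
Reactants: 10 di-tert-butyl (1R,2S,3R,4S)-3,4-diformyl-3,4-dimethylcyclobutane-1,2-dicarboxylate; 11 methyl 2-methyl-3-oxobutanoate
Product: 13 di-tert-butyl (1R,2S,3R,4S)-3,4-bis(1-hydroxy-5-methoxy-4-methyl-3,5-dioxopentyl)-3,4-dimethylcyclobutane-1,2-dicarboxylate (carbinol and CHMe centres of the arms as a mixture), via sodium lithium dianion 12 (not isolated)
Conditions: 11 (3.5 equiv), NaH (3.5 equiv), THF, 0 °C; n-BuLi (3.5 equiv), 0 °C; 10 added at −78 °C, then −40 °C; AcOH, −78 °C
Reagents that add atoms: none
Why: The dianion 12 carries its most reactive carbanion at the terminal CH2, which adds to each neopentyl formyl group of 10 in an aldol addition and forms both pyranone C5–C6 bonds; the closest known reaction type is the γ-selective aldol addition of acetoacetate dianions to aldehydes. No ring is closed in this step; the two pyranone rings close in step 9. The new carbinol centres and the CHMe centres of the arms form without control, which is of no consequence because all of them become sp2 in steps 8 and 9. The step needs γ- over α-attack (the α-carbon is the stabilised, fully substituted enolate carbon), aldehyde over ester attack (the ring esters are tert-butyl and flanked by quaternary carbons) and no epimerisation of the ring CH centres (addition at −78 °C should be far faster than deprotonation of the hindered ester α-hydrogens, and the quaternary carbons cannot enolise). The alkoxide of the first adduct may close reversibly on the neighbouring cis-formyl group as a lactolate, so 10 is added to excess 12 and the mixture is warmed to −40 °C to draw this equilibrium to the bis-adduct; lactonisation onto a ring ester is excluded because each arm is trans to the ester on the adjacent carbon.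

Step 8
Reactants: 13 di-tert-butyl (1R,2S,3R,4S)-3,4-bis(1-hydroxy-5-methoxy-4-methyl-3,5-dioxopentyl)-3,4-dimethylcyclobutane-1,2-dicarboxylate
Product: 14 di-tert-butyl (1R,2S,3R,4S)-3,4-bis(5-methoxy-4-methyl-1,3,5-trioxopentyl)-3,4-dimethylcyclobutane-1,2-dicarboxylate
Conditions: Dess–Martin periodinane (2.4 equiv), CH2Cl2, 0 °C → rt
Reagents that add atoms: none
Why: Dess–Martin oxidation converts both neopentyl secondary alcohols into ketones under near-neutral conditions, which removes the uncontrolled carbinol centres and leaves the tert-butyl esters and ring centres untouched.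

Step 9
Reactants: 14 di-tert-butyl (1R,2S,3R,4S)-3,4-bis(5-methoxy-4-methyl-1,3,5-trioxopentyl)-3,4-dimethylcyclobutane-1,2-dicarboxylate
Product: 15 di-tert-butyl (1R,2S,3R,4S)-3,4-bis(4-hydroxy-3-methyl-2-oxo-2H-pyran-6-yl)-3,4-dimethylcyclobutane-1,2-dicarboxylate
Conditions: DBU (4 equiv), toluene, rt → 50 °C; aq. citric acid work-up
Reagents that add atoms: none
Why: DBU enolises each 3,5-diketo ester and the C5 enolate oxygen acylates the methyl ester (6-exo-trig lactonisation with loss of methanol) to close both 4-hydroxy-2-pyranone rings; with both arms held as delocalised enolates the ring-bound ketones are not electrophilic, so aldol closure between the arms should not compete, and DBU is too weak to touch the ester α-CH centres.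

Step 10
Reactants: 15 di-tert-butyl (1R,2S,3R,4S)-3,4-bis(4-hydroxy-3-methyl-2-oxo-2H-pyran-6-yl)-3,4-dimethylcyclobutane-1,2-dicarboxylate
Product: 16 di-tert-butyl (1R,2S,3R,4S)-3,4-bis(4-methoxy-3-methyl-2-oxo-2H-pyran-6-yl)-3,4-dimethylcyclobutane-1,2-dicarboxylate
Conditions: Me2SO4 (2.5 equiv), K2CO3 (3 equiv), acetone, 50 °C
Reagents that add atoms: dimethyl sulfate, COS(=O)(=O)OC
Why: Methylation of the 4-hydroxy-2-pyranone anion with the hard electrophile dimethyl sulfate is the standard route to 4-methoxy-2-pyranones and should take place at the 4-oxygen, C3 being blocked by its methyl group.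

Step 11
Reactants: 16 di-tert-butyl (1R,2S,3R,4S)-3,4-bis(4-methoxy-3-methyl-2-oxo-2H-pyran-6-yl)-3,4-dimethylcyclobutane-1,2-dicarboxylate
Product: 17 (1R,2S,3R,4S)-3,4-bis(4-methoxy-3-methyl-2-oxo-2H-pyran-6-yl)-3,4-dimethylcyclobutane-1,2-dicarboxylic acid (CNP0574758.1)
Conditions: TFA/CH2Cl2 (1:1), 0 °C → rt
Reagents that add atoms: none
Why: Acidolysis of the tert-butyl esters (E1 loss of isobutene) frees both acids without base, so the ring CH centres keep their configuration and the methoxypyranones, which are stable to TFA, are untouched.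

**Compound list**
1 | maleic anhydride | O=C1C=CC(=O)O1 | starting material
2 | but-2-yne | CC#CC | starting material
3 | cis-3,4-dimethylcyclobut-3-ene-1,2-dicarboxylic anhydride (meso) | CC1=C(C)[C@@H]2C(=O)OC(=O)[C@H]12 | intermediate
4 | cis-2-(tert-butoxycarbonyl)-3,4-dimethylcyclobut-3-ene-1-carboxylic acid (racemic, one enantiomer drawn) | CC1=C(C)[C@H](C(=O)OC(C)(C)C)[C@@H]1C(=O)O | intermediate
5 | di-tert-butyl cis-3,4-dimethylcyclobut-3-ene-1,2-dicarboxylate (meso) | CC1=C(C)[C@H](C(=O)OC(C)(C)C)[C@@H]1C(=O)OC(C)(C)C | intermediate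
6 | 2,3-bis(tert-butoxycarbonyl)-1,4-dimethylbicyclo[2.2.0]hexane-5,6-dicarboxylic anhydride (meso; esters exo, anhydride drawn exo) | O=C1OC(=O)[C@@H]2[C@H]1[C@@]3(C)[C@H](C(=O)OC(C)(C)C)[C@H](C(=O)OC(C)(C)C)[C@@]23C | intermediate
7 | 2,3-bis(tert-butoxycarbonyl)-1,4-dimethylbicyclo[2.2.0]hexane-5,6-dicarboxylic acid (cis-diacid, not isolated) | OC(=O)[C@@H]1[C@H](C(=O)O)[C@@]2(C)[C@H](C(=O)OC(C)(C)C)[C@H](C(=O)OC(C)(C)C)[C@@]12C | intermediate
8 | di-tert-butyl 1,4-dimethylbicyclo[2.2.0]hex-5-ene-2,3-dicarboxylate (meso; esters exo) | C1=C[C@@]2(C)[C@H](C(=O)OC(C)(C)C)[C@H](C(=O)OC(C)(C)C)[C@@]12C | intermediate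
9 | secondary ozonide of 8 (1,2,4-trioxolane bridging the two former alkene carbons; orientation of the peroxide bridge not defined; not isolated) | O1OC2OC1[C@@]3(C)[C@H](C(=O)OC(C)(C)C)[C@H](C(=O)OC(C)(C)C)[C@@]23C | intermediate
10 | di-tert-butyl (1R,2S,3R,4S)-3,4-diformyl-3,4-dimethylcyclobutane-1,2-dicarboxylate (meso) | O=C[C@@]1(C)[C@H](C(=O)OC(C)(C)C)[C@H](C(=O)OC(C)(C)C)[C@@]1(C)C=O | intermediate
11 | methyl 2-methyl-3-oxobutanoate | COC(=O)C(C)C(C)=O | starting material
12 | sodium lithium dianion of methyl 2-methyl-3-oxobutanoate (not isolated) | C=C([O-])C(C)=C([O-])OC.[Na+].[Li+] | intermediate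
13 | di-tert-butyl (1R,2S,3R,4S)-3,4-bis(1-hydroxy-5-methoxy-4-methyl-3,5-dioxopentyl)-3,4-dimethylcyclobutane-1,2-dicarboxylate (arm centres as a mixture) | COC(=O)C(C)C(=O)CC(O)[C@@]1(C)[C@H](C(=O)OC(C)(C)C)[C@H](C(=O)OC(C)(C)C)[C@@]1(C)C(O)CC(=O)C(C)C(=O)OC | intermediate
14 | di-tert-butyl (1R,2S,3R,4S)-3,4-bis(5-methoxy-4-methyl-1,3,5-trioxopentyl)-3,4-dimethylcyclobutane-1,2-dicarboxylate | COC(=O)C(C)C(=O)CC(=O)[C@@]1(C)[C@H](C(=O)OC(C)(C)C)[C@H](C(=O)OC(C)(C)C)[C@@]1(C)C(=O)CC(=O)C(C)C(=O)OC | intermediate
15 | di-tert-butyl (1R,2S,3R,4S)-3,4-bis(4-hydroxy-3-methyl-2-oxo-2H-pyran-6-yl)-3,4-dimethylcyclobutane-1,2-dicarboxylate | Cc1c(O)cc([C@@]2(C)[C@H](C(=O)OC(C)(C)C)[C@H](C(=O)OC(C)(C)C)[C@@]2(C)c2cc(O)c(C)c(=O)o2)oc1=O | intermediate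
16 | di-tert-butyl (1R,2S,3R,4S)-3,4-bis(4-methoxy-3-methyl-2-oxo-2H-pyran-6-yl)-3,4-dimethylcyclobutane-1,2-dicarboxylate | COc1cc([C@@]2(C)[C@H](C(=O)OC(C)(C)C)[C@H](C(=O)OC(C)(C)C)[C@@]2(C)c2cc(OC)c(C)c(=O)o2)oc(=O)c1C | intermediate
17 | (1R,2S,3R,4S)-3,4-bis(4-methoxy-3-methyl-2-oxo-2H-pyran-6-yl)-3,4-dimethylcyclobutane-1,2-dicarboxylic acid (meso) | COc1cc([C@@]2(C)[C@H](C(=O)O)[C@H](C(=O)O)[C@@]2(C)c2cc(OC)c(C)c(=O)o2)oc(=O)c1C | target

**Step count and risks**

Total step count: 11. Longest linear sequence: 11 steps (1 and 2 to 17).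

Steps most likely to fail:

1. Step 7 (key step). The second addition may stall because the first aldolate closes onto the neighbouring cis-formyl group, or the strongly basic dianion may deprotonate and epimerise the ring CH centres next to the tert-butyl esters on warming. The fallback sets out from 10 and 11 and returns at 13, using a Lewis-acid vinylogous Mukaiyama aldol in place of the dianion. Compound 11 with TMSCl/Et3N should give methyl 2-methyl-3-(trimethylsilyloxy)but-2-enoate F1. LDA then TMSCl should convert this into 1-methoxy-2-methyl-1,3-bis(trimethylsilyloxy)buta-1,3-diene F2. Dialdehyde 10 with F2 (3 equiv) and BF3·OEt2 in CH2Cl2 at −78 °C, followed by aqueous work-up, should give 13 without any strongly basic species.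

2. Step 5. The lead(IV) bis-decarboxylation may give little alkene because of competing acetoxylation or lactone formation at the intermediate radical or cation stage. The fallback sets out from 5 and returns at 10, replacing steps 4–6. Acetone-sensitised [2+2] photocycloaddition of vinylene carbonate to 5, again anti to the esters, should give di-tert-butyl 1,4-dimethylbicyclo[2.2.0]hexane-2,3-dicarboxylate 5,6-cyclic carbonate F3. K2CO3 in MeOH should release di-tert-butyl cis-5,6-dihydroxy-1,4-dimethylbicyclo[2.2.0]hexane-2,3-dicarboxylate F4. Glycol cleavage with NaIO4 on silica in CH2Cl2 should then give 10 directly.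

3. Step 4. The crossed photocycloaddition may lose out to dimerisation of maleic anhydride, to hydrogen abstraction from 5 by the sensitiser, or to slow addition at the hindered tetrasubstituted alkene. The fallback sets out from 1 and commercial 2,3-dimethylmaleic anhydride and returns at 10, replacing steps 1–6.
   - Sensitised crossed photodimerisation should give cis,trans,cis-1,2-dimethylcyclobutane-1,2,3,4-tetracarboxylic 1,2:3,4-dianhydride F5, with the anhydride rings on opposite faces, to be separated from the two homodimers.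
   - t-BuOH/DMAP should open only the unhindered CH–CH anhydride, giving the half-ester acid with the tetrasubstituted anhydride retained F6.
   - tert-Butyl trichloroacetimidate should give the di-tert-butyl ester anhydride F7.
   - LiBH4 in THF should reduce the remaining anhydride to di-tert-butyl (1R,2S,3R,4S)-3,4-bis(hydroxymethyl)-3,4-dimethylcyclobutane-1,2-dicarboxylate F8.
   - Swern oxidation should give 10.

**Further compounds**
F1 | step 7 | methyl 2-methyl-3-(trimethylsilyloxy)but-2-enoate | CC(O[Si](C)(C)C)=C(C)C(=O)OC
F2 | step 7 | 1-methoxy-2-methyl-1,3-bis(trimethylsilyloxy)buta-1,3-diene | C=C(O[Si](C)(C)C)C(C)=C(OC)O[Si](C)(C)C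
F3 | step 5 | di-tert-butyl 1,4-dimethylbicyclo[2.2.0]hexane-2,3-dicarboxylate 5,6-cyclic carbonate (meso; esters exo, carbonate drawn exo) | O=C1O[C@@H]2[C@H](O1)[C@@]3(C)[C@H](C(=O)OC(C)(C)C)[C@H](C(=O)OC(C)(C)C)[C@@]23C
F4 | step 5 | di-tert-butyl cis-5,6-dihydroxy-1,4-dimethylbicyclo[2.2.0]hexane-2,3-dicarboxylate (meso) | O[C@@H]1[C@H](O)[C@@]2(C)[C@H](C(=O)OC(C)(C)C)[C@H](C(=O)OC(C)(C)C)[C@@]12C
F5 | step 4 | cis,trans,cis-1,2-dimethylcyclobutane-1,2,3,4-tetracarboxylic 1,2:3,4-dianhydride (meso) | O=C1OC(=O)[C@@]2(C)[C@@H]3C(=O)OC(=O)[C@@H]3[C@@]12C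
F6 | step 4 | 3-(tert-butoxycarbonyl)-1,2-dimethylcyclobutane-1,2,4-tricarboxylic acid 1,2-anhydride (racemic, one enantiomer drawn) | O=C1OC(=O)[C@@]2(C)[C@H](C(=O)OC(C)(C)C)[C@H](C(=O)O)[C@@]12C
F7 | step 4 | 3,4-bis(tert-butoxycarbonyl)-1,2-dimethylcyclobutane-1,2-dicarboxylic anhydride (meso) | O=C1OC(=O)[C@@]2(C)[C@H](C(=O)OC(C)(C)C)[C@H](C(=O)OC(C)(C)C)[C@@]12C
F8 | step 4 | di-tert-butyl (1R,2S,3R,4S)-3,4-bis(hydroxymethyl)-3,4-dimethylcyclobutane-1,2-dicarboxylate (meso) | OC[C@@]1(C)[C@H](C(=O)OC(C)(C)C)[C@H](C(=O)OC(C)(C)C)[C@@]1(C)CO
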